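Readings and results were computed for an exercise; scatter was added.

Decide from the summer run what to do with this flask at 20 h and what to charge next time, beginning with where the starting material went.

| setting | summer | winter | flask |
|---|---|---|---|
| starting material | 0.15 M | 0.15 M | 0.15 M |
| reagent | 0.195 M | 0.195 M | 0.195 M |
| protic impurity | 0.075 M | 0.075 M | 0.0750 M |
| free catalyst | 75 µM | 75 µM | 75 µM |
| temperature | 80 °C | 86 °C | 80 °C |
| remark | the very flask that is asked about, followed so far | run made earlier |  |
| time |  |  | 20 h |

| run | time / h | product / % | starting material / % |
|---|---|---|---|
| summer | 1.33 | 20 | 61 |
| summer | 4.00 | 57 | 18 |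
| summer | 8.00 | 71 | 1 |
| summer | 12.0 | 69 | 0 |
| summer | 15.0 | 70 | 0 |
| winter | 1.33 | 34 | 47 |
| winter | 4.00 | 70 | 4 |
| winter | 8.00 | 76 | 1 |
| winter | 12.0 | 73 | 0 |
| winter | 15.0 | 70 | 0 |

(each reading ± 2 percentage points)

- beta: change nothing and wait 6.0 h more
- eta: at 20 h take out 90% of the product then present, then wait 6.0 h
- delta: at 20 h add free catalyst, 100% of the amount charged, then wait 6.0 h
- alpha: at 20 h add reagent, 50.0% of the amount charged, then wait 6.0 h
- theta: at 20 h raise the temperature by 15 K, then wait 6.0 h

- what is taken out of product is counted as made
- additions bring no volume worth counting

* product, in percent of the starting material first charged, at 20 h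
* what to do for the largest gain in product; "none" if nothing gains more than 2 percentage points (beta / eta / delta / alpha / theta / none)
* product present, with what was taken out counted in, in percent of the starting material first charged, after beta
* product present, with what was taken out counted in, in percent of the starting material first charged, after alpha

In the summer run, which is this flask followed so far, starting material reads 1% at 8.00 h and 0% at 15.0 h, while product from 8.00 h on averages 70.0%. The winter run slips by 6 percentage points over that span, but a reading scatters by 2 points and the summer readings stay flat, so we count no decay and commit to 70.0% at 20 h, after beta and after alpha alike. Since the starting material reading of 0% is less than the margin of 2 points, we choose none of the options and leave this flask alone.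

The next charge is the real decision, because 30.0% of the starting material is missing. Suppose protic impurity, at concentration H, takes starting material one to one, so that the summer run ends with H = 0.0300 M. If product, at concentration P, and this side path are both first order in starting material, with the catalyst held in one resting state, then starting material and time cancel from the ratio of rates. That leaves dH/dP = −σH, which integrates to H equals its charge times exp(−σP). The plateau gives σ = 8.73 M⁻¹, the impurity toll, a selectivity factor that counts the logarithmic fall of protic impurity per unit of product concentration made. The readings at 1.33 h, with their scatter, give 15.9 M⁻¹, so we carry σ as an average over the run. We would therefore charge less protic impurity next time.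

The forecast gives 68% at 20 h, lower than our plateau, with 66% after beta, 66% after alpha and none as the best choice, on the ground: “That loss looks like an irreversible side path, not a reservoir”.

The flask gives 70.9% at 20 h, 70.9% after beta, 70.9% after alpha, and none as the best choice.

    reagent + free catalyst → catalyst intermediate A (k = 36.2 M⁻¹ s⁻¹, Ea = 42.0 kJ mol⁻¹)
    catalyst intermediate A → catalyst intermediate B (k = 0.246 s⁻¹, Ea = 101 kJ mol⁻¹)
    starting material + catalyst intermediate B → catalyst intermediate C (k = 4.41 M⁻¹ s⁻¹, Ea = 69.0 kJ mol⁻¹)
    catalyst intermediate C ⇌ catalyst intermediate D (K = 4.60, k = 0.467 s⁻¹, Ea = 85.0 kJ mol⁻¹, ΔH = −3.00 kJ mol⁻¹)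
    catalyst intermediate D → free catalyst + product (k = 0.457 s⁻¹, Ea = 83.0 kJ mol⁻¹)
    starting material + protic impurity → quenched substrate (k = 7.45 × 10⁻⁴ M⁻¹ s⁻¹, Ea = 63.0 kJ mol⁻¹)
    (constants at 80 °C)

Read forward with σ, the 70.9% of product in this flask should leave 39.6% of the protic impurity, and the flask holds 41.7% at 20.0 h. The neighbouring flask is charged with 0.030 M of protic impurity and is otherwise the same. There, with 0% of the starting material left, product plus quenched substrate must equal the starting material charged, the quenched substrate being the impurity charge times one minus exp(−σP). Solving this by iteration gives 86.4% product. Simulated, that neighbouring flask gives 86.5% product, with 33% of its protic impurity left.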